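**Retrosynthetic overview**

1. The target is a 5-hydroxy-7-methoxychromen-4-one (rings A and C) whose C2–C3 edge carries a 2,3-dihydro-1-benzoxepine (ring D on resorcinol ring B). Its one stereocentre is the (R)-configured oxepine CH that bears CMe2OH.
2. Feature used: in pyranone ring C, both C3–C4 and O1–C8a tie ring A to the O=C–CH2 (enol) unit of a chiral 1-benzoxepin-5-one. The two oxygens ortho to C4a (O1 on C8a, OH on C5) are equivalent before closure, so ring A enters as a 2,6-difluoro-4-methoxybenzoyl group.
3. Key disconnection: enolate C-aroylation (C3–C4), then fluoride-displacing closure (O1–C8a). Afterwards the surviving C5–F is exchanged for OH, C6 is iodinated under control of the free C5–OH, and the (E)-3-methylbut-1-enyl group is attached by Suzuki coupling.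
4. Benzoxepinone: aryl ketone from an ortho-lithiated phenoxide and an epoxy Weinreb amide, then ring D by 7-exo phenoxide opening of the (S)-epoxide (Shi epoxidation with the enantiomeric ketone), with inversion to (R).
5. Ring order: B (bought) → D → C fused onto A (bought). The stereocentre is set in step 2, inverted once in step 5 and not touched afterwards.

Key step: step 8

Remark: "3,2′-bridged flavone" below means a 2-arylchromen-4-one (O1, C2–C4, C4a, C5–C8, C8a; aryl ring B = C1′–C6′) whose C3 and C2′ are joined by –CH2–CH[C(CH3)2OR]–O– (CH2 on C3, O on C2′; oxepine ring D) with (R) configuration at the bridge CH; the L-fructose-derived enantiomer of the Shi ketone is assumed to be at hand (it can be made from L-sorbose).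

**Route**

Step 1
Reactants: 1 methyl 5-methylhex-4-enoate
Product: 2 N-methoxy-N,5-dimethylhex-4-enamide
Conditions: MeNH(OMe)·HCl, i-PrMgCl, THF, −20 → 0 °C
Reagents that add atoms: N,O-dimethylhydroxylamine hydrochloride, CNOC.Cl
Why: Aminolysis of the ester by the chloromagnesium amide formed in the flask is the standard ester-to-Weinreb-amide conversion, and the isolated trisubstituted alkene is inert to it.

Step 2
Reactants: 2 N-methoxy-N,5-dimethylhex-4-enamide
Product: 3 3-[(2S)-3,3-dimethyloxiran-2-yl]-N-methoxy-N-methylpropanamide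
Conditions: 1,2:4,5-di-O-isopropylidene-β-L-erythro-2,3-hexodiulo-2,6-pyranose (ent-Shi ketone, 30 mol %), Oxone (2KHSO5·KHSO4·K2SO4), K2CO3, Bu4NHSO4, MeCN–CH2(OMe)2/aq Na2B4O7 buffer (pH ≈ 10.5), 0 °C
Reagents that add atoms: potassium peroxymonosulfate (the oxidant in Oxone), [K+].[O-]S(=O)(=O)OO
Why: Shi asymmetric epoxidation, in which the chiral dioxirane transfers oxygen to the trisubstituted olefin through a spiro transition state; the D-fructose-derived ketone is known to give the (R)-epoxide with R–CH2–CH=CMe2 olefins, so its enantiomer is used to set the (S)-epoxide carbon that is inverted to (R) in step 5.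

Step 3
Reactants: 4 4-bromoresorcinol
Product: 5 5-(benzyloxy)-2-bromophenol
Conditions: BnBr (1.0 equiv), K2CO3 (1.0 equiv), acetone, rt
Reagents that add atoms: benzyl bromide, BrCc1ccccc1
Why: Williamson etherification in which the hydroxyl para to bromine, the less hindered one with the more nucleophilic phenoxide, should react preferentially; the minor regioisomer and the bis-ether are to be removed by chromatography and the regiochemistry checked by NOE.

Step 4
Reactants: 5 5-(benzyloxy)-2-bromophenol; 3 3-[(2S)-3,3-dimethyloxiran-2-yl]-N-methoxy-N-methylpropanamide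
Product: 7 1-[4-(benzyloxy)-2-hydroxyphenyl]-3-[(2S)-3,3-dimethyloxiran-2-yl]propan-1-one, via dilithio phenoxide 6 (not isolated)
Conditions: n-BuLi (1.0 equiv), THF, −78 °C; t-BuLi (2.0 equiv), −78 °C; 3, −78 → −20 °C; H2O
Reagents that add atoms: none
Why: Deprotonation and bromine–lithium exchange give the O,C-dilithio species, whose aryl carbanion adds to the Weinreb amide to form a chelated tetrahedral adduct that releases the ketone only on quench (Weinreb ketone synthesis), while the hindered trisubstituted epoxide is not opened by an organolithium at low temperature without a Lewis acid.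

Step 5
Reactants: 7 1-[4-(benzyloxy)-2-hydroxyphenyl]-3-[(2S)-3,3-dimethyloxiran-2-yl]propan-1-one
Product: 8 (2R)-8-(benzyloxy)-2-(2-hydroxypropan-2-yl)-3,4-dihydro-1-benzoxepin-5(2H)-one
Conditions: K2CO3 (0.5 equiv), DMF, 70 °C
Reagents that add atoms: none
Why: Base-mediated phenol–epoxide cyclisation, a known way to close benzo-fused cyclic ethers that carry a 2-(2-hydroxypropan-2-yl) group: the phenoxide attacks the less substituted epoxide carbon (7-exo-tet SN2), so the C–O bond forms with inversion and the (S)-epoxide gives the (R)-ether, and carbonate is too weak to enolise the ketone.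

Step 6
Reactants: 8 (2R)-8-(benzyloxy)-2-(2-hydroxypropan-2-yl)-3,4-dihydro-1-benzoxepin-5(2H)-one
Product: 9 (2R)-8-(benzyloxy)-2-[2-(triethylsilyloxy)propan-2-yl]-3,4-dihydro-1-benzoxepin-5(2H)-one
Conditions: TESOTf, 2,6-lutidine, CH2Cl2, −78 → 0 °C; aq NaHCO3
Reagents that add atoms: triethylsilyl trifluoromethanesulfonate, CC[Si](CC)(CC)OS(=O)(=O)C(F)(F)F
Why: Silyl triflate/2,6-lutidine silylation is the standard way to cap a hindered tertiary alcohol, which must be masked because its alkoxide would compete for the acid chloride in step 8; any silyl enol ether formed at the ketone is hydrolysed on work-up.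

Step 7
Reactants: 10 2,6-difluoro-4-methoxybenzoic acid
Product: 11 2,6-difluoro-4-methoxybenzoyl chloride
Conditions: (COCl)2, DMF (cat.), CH2Cl2, 0 °C → rt
Reagents that add atoms: oxalyl chloride, O=C(Cl)C(=O)Cl
Why: Vilsmeier-type activation of the carboxylic acid by oxalyl chloride/DMF gives the acid chloride with only gaseous by-products, and the electron-poor ring is inert.

Step 8
Reactants: 9 (2R)-8-(benzyloxy)-2-[2-(triethylsilyloxy)propan-2-yl]-3,4-dihydro-1-benzoxepin-5(2H)-one; 11 2,6-difluoro-4-methoxybenzoyl chloride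
Product: 14 (R)-4′-benzyloxy-5-fluoro-7-methoxy-3,2′-bridged flavone TES ether, via lithium enolate 12 (not isolated), via fluoroaryl diketone 13 (not isolated)
Conditions: LiN(SiMe3)2 (2.5 equiv), THF, −78 °C; 11, −78 → 0 °C; DMPU, 60 °C
Reagents that add atoms: none
Why: LiN(SiMe3)2 converts the ketone, whose only α-hydrogens are on C4 of the oxepinone, into lithium enolate 12, which attacks the acid chloride at carbon (Claisen-type C-aroylation, forming C3–C4 of the chromenone); the second equivalent of base deprotonates diketone 13 at once, which pulls the acylation towards carbon and lets any enol ester formed by O-acylation act as an acyl donor towards remaining enolate. On warming, the enolate oxygen that stems from the oxepinone carbonyl adds to a fluorine-bearing carbon ortho to the aroyl carbonyl and fluoride leaves (intramolecular SNAr by addition–elimination through a Meisenheimer intermediate), which closes pyranone ring C in a 6-exo-trig mode and forms O1–C8a. The closest known reaction is the one-pot chromone synthesis from ketone enolates and 2-fluorobenzoyl chlorides. No stereocentre is formed, and the existing one lies γ to the carbonyl, carries no acidic hydrogen and has no leaving group β to the enolate carbon, so it should not be affected. The selectivities needed are C- over O-acylation (lithium counter-ion, low temperature, excess base trapping the diketonate), the site of enolisation (a single enolisable CH2) and the choice of fluoride (the two ortho fluorides are equivalent by symmetry, so either closure gives the same product). The remaining C5 fluoride, ortho to the carbonyl-bearing C4a, is kept as a latent hydroxyl.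

Step 9
Reactants: 14 (R)-4′-benzyloxy-5-fluoro-7-methoxy-3,2′-bridged flavone TES ether
Product: 15 (R)-4′,5-bis(benzyloxy)-7-methoxy-3,2′-bridged flavone TES ether
Conditions: BnOH (2 equiv), NaH (1.5 equiv), THF–DMF, 0 → 50 °C
Reagents that add atoms: benzyl alcohol, OCc1ccccc1
Why: SNAr of the C5 fluoride, which is activated by the peri C4 carbonyl (the Meisenheimer charge is delocalised onto it, and the C7 methoxy group and O1 are meta to the reacting carbon), as known for 5-fluorochromones; ring B carries a benzyl and not a silyl ether at this stage because an aryl silyl ether would not survive the alkoxide.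

Step 10
Reactants: 15 (R)-4′,5-bis(benzyloxy)-7-methoxy-3,2′-bridged flavone TES ether
Product: 16 (R)-4′,5-dihydroxy-7-methoxy-3,2′-bridged flavone TES ether
Conditions: H2 (1 atm), Pd/C (10 wt %), EtOAc–THF, rt
Reagents that add atoms: none
Why: Hydrogenolysis of both aryl benzyl ethers over palladium on carbon; the tetrasubstituted C2=C3 bond of the vinylogous ester and, in a non-protic solvent, the tertiary TES ether should not be affected.

Step 11
Reactants: 16 (R)-4′,5-dihydroxy-7-methoxy-3,2′-bridged flavone TES ether
Product: 17 (R)-5-hydroxy-7-methoxy-4′-(triisopropylsilyloxy)-3,2′-bridged flavone TES ether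
Conditions: TIPSCl, imidazole, DMF, 0 °C → rt
Reagents that add atoms: triisopropylsilyl chloride, CC(C)[Si](Cl)(C(C)C)C(C)C
Why: Chemoselective phenol silylation: the C5 hydroxyl is locked in a hydrogen bond to the C4 carbonyl and is unreactive, so only the C4′ phenol is silylated, and the bulky, weakly donating silyl ether then shields ring B during the iodination.

Step 12
Reactants: 17 (R)-5-hydroxy-7-methoxy-4′-(triisopropylsilyloxy)-3,2′-bridged flavone TES ether
Product: 18 (R)-5-hydroxy-6-iodo-7-methoxy-4′-(triisopropylsilyloxy)-3,2′-bridged flavone TES ether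
Conditions: BnMe3N+ ICl2− (1.05 equiv), CaCO3, CH2Cl2–MeOH, rt
Reagents that add atoms: benzyltrimethylammonium dichloroiodate, C[N+](C)(C)Cc1ccccc1.Cl[I-]Cl
Why: Electrophilic aromatic iodination directed by the free, chelated C5 phenol to its ortho position C6, the outcome known for 5-hydroxy-7-alkoxyflavones with this reagent; CaCO3 takes up the HCl so that the TES ether should survive.

Step 13
Reactants: 19 3-methylbut-1-yne
Product: 20 (E)-4,4,5,5-tetramethyl-2-(3-methylbut-1-enyl)-1,3,2-dioxaborolane
Conditions: pinacolborane, Cp2Zr(H)Cl (5 mol %), Et3N (10 mol %), neat, sealed tube, 50 °C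
Reagents that add atoms: pinacolborane, [H]B1OC(C)(C)C(C)(C)O1
Why: Zirconocene-hydride-catalysed hydroboration of a terminal alkyne with pinacolborane is a syn addition with boron at the terminal carbon, so the (E)-alkenylboronate is expected.

Step 14
Reactants: 18 (R)-5-hydroxy-6-iodo-7-methoxy-4′-(triisopropylsilyloxy)-3,2′-bridged flavone TES ether; 20 (E)-4,4,5,5-tetramethyl-2-(3-methylbut-1-enyl)-1,3,2-dioxaborolane
Product: 21 (R)-5-hydroxy-7-methoxy-6-[(E)-3-methylbut-1-enyl]-4′-(triisopropylsilyloxy)-3,2′-bridged flavone TES ether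
Conditions: Pd(OAc)2 (5 mol %), SPhos (2-dicyclohexylphosphino-2′,6′-dimethoxybiphenyl, 10 mol %), K3PO4, THF–H2O, 60 °C
Reagents that add atoms: none
Why: Suzuki–Miyaura coupling (oxidative addition of zerovalent palladium into the C6–I bond, transmetalation of the alkenylboronate, reductive elimination) proceeds with retention of the (E) geometry; SPhos is chosen for the doubly ortho-substituted iodide, and the free phenol and both silyl ethers should tolerate the mild aqueous phosphate.

Step 15
Reactants: 21 (R)-5-hydroxy-7-methoxy-6-[(E)-3-methylbut-1-enyl]-4′-(triisopropylsilyloxy)-3,2′-bridged flavone TES ether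
Product: 22 CNP0216454.1, (R)-4′,5-dihydroxy-7-methoxy-6-[(E)-3-methylbut-1-enyl]-3,2′-bridged flavone with free carbinol
Conditions: Bu4NF (3 equiv), THF, 0 → 40 °C; H2O
Reagents that add atoms: none
Why: Fluoride-mediated desilylation cleaves both Si–O bonds through pentacoordinate silicon (aryl TIPS ether quickly, tertiary TES ether on gentle warming) without touching the alkene or the stereocentre, which should give the target.

**Compound list**

1 | methyl 5-methylhex-4-enoate | COC(=O)CCC=C(C)C | starting material
2 | N-methoxy-N,5-dimethylhex-4-enamide | CON(C)C(=O)CCC=C(C)C | intermediate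
3 | 3-[(2S)-3,3-dimethyloxiran-2-yl]-N-methoxy-N-methylpropanamide | CON(C)C(=O)CC[C@@H]1OC1(C)C | intermediate
4 | 4-bromoresorcinol (4-bromobenzene-1,3-diol) | Oc1ccc(Br)c(O)c1 | starting material
5 | 5-(benzyloxy)-2-bromophenol | Oc1cc(OCc2ccccc2)ccc1Br | intermediate
6 | lithium 5-(benzyloxy)-2-lithiophenoxide (dilithio phenoxide) | [Li]Oc1cc(OCc2ccccc2)ccc1[Li] | intermediate (not isolated)
7 | 1-[4-(benzyloxy)-2-hydroxyphenyl]-3-[(2S)-3,3-dimethyloxiran-2-yl]propan-1-one | O=C(CC[C@@H]1OC1(C)C)c1ccc(OCc2ccccc2)cc1O | intermediate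
8 | (2R)-8-(benzyloxy)-2-(2-hydroxypropan-2-yl)-3,4-dihydro-1-benzoxepin-5(2H)-one | O=C1CC[C@H](C(C)(C)O)Oc2cc(OCc3ccccc3)ccc21 | intermediate
9 | (2R)-8-(benzyloxy)-2-[2-(triethylsilyloxy)propan-2-yl]-3,4-dihydro-1-benzoxepin-5(2H)-one | O=C1CC[C@H](C(C)(C)O[Si](CC)(CC)CC)Oc2cc(OCc3ccccc3)ccc21 | intermediate (key-step precursor)
10 | 2,6-difluoro-4-methoxybenzoic acid | COc1cc(F)c(C(=O)O)c(F)c1 | starting material
11 | 2,6-difluoro-4-methoxybenzoyl chloride | COc1cc(F)c(C(Cl)=O)c(F)c1 | intermediate
12 | lithium enolate of 9 (lithium (2R)-8-(benzyloxy)-2-[2-(triethylsilyloxy)propan-2-yl]-2,3-dihydro-1-benzoxepin-5-olate) | [Li]OC1=CC[C@H](C(C)(C)O[Si](CC)(CC)CC)Oc2cc(OCc3ccccc3)ccc21 | intermediate (not isolated)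
13 | (2R)-8-(benzyloxy)-4-(2,6-difluoro-4-methoxybenzoyl)-2-[2-(triethylsilyloxy)propan-2-yl]-3,4-dihydro-1-benzoxepin-5(2H)-one (C4 epimers/enol, fluoroaryl diketone) | COc1cc(F)c(C(=O)C2C[C@H](C(C)(C)O[Si](CC)(CC)CC)Oc3cc(OCc4ccccc4)ccc3C2=O)c(F)c1 | intermediate (not isolated)
14 | (R)-4′-benzyloxy-5-fluoro-7-methoxy-3,2′-bridged flavone TES ether | COc1cc2oc3c(c(=O)c2c(F)c1)C[C@H](C(C)(C)O[Si](CC)(CC)CC)Oc1cc(OCc2ccccc2)ccc1-3 | intermediate (key-step product)
15 | (R)-4′,5-bis(benzyloxy)-7-methoxy-3,2′-bridged flavone TES ether | COc1cc2oc3c(c(=O)c2c(OCc4ccccc4)c1)C[C@H](C(C)(C)O[Si](CC)(CC)CC)Oc1cc(OCc5ccccc5)ccc1-3 | intermediate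
16 | (R)-4′,5-dihydroxy-7-methoxy-3,2′-bridged flavone TES ether | COc1cc2oc3c(c(=O)c2c(O)c1)C[C@H](C(C)(C)O[Si](CC)(CC)CC)Oc1cc(O)ccc1-3 | intermediate
17 | (R)-5-hydroxy-7-methoxy-4′-(triisopropylsilyloxy)-3,2′-bridged flavone TES ether | COc1cc2oc3c(c(=O)c2c(O)c1)C[C@H](C(C)(C)O[Si](CC)(CC)CC)Oc1cc(O[Si](C(C)C)(C(C)C)C(C)C)ccc1-3 | intermediate
18 | (R)-5-hydroxy-6-iodo-7-methoxy-4′-(triisopropylsilyloxy)-3,2′-bridged flavone TES ether | COc1cc2oc3c(c(=O)c2c(O)c1I)C[C@H](C(C)(C)O[Si](CC)(CC)CC)Oc1cc(O[Si](C(C)C)(C(C)C)C(C)C)ccc1-3 | intermediate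
19 | 3-methylbut-1-yne | CC(C)C#C | starting material
20 | (E)-4,4,5,5-tetramethyl-2-(3-methylbut-1-enyl)-1,3,2-dioxaborolane | CC(C)/C=C/B1OC(C)(C)C(C)(C)O1 | intermediate
21 | (R)-5-hydroxy-7-methoxy-6-[(E)-3-methylbut-1-enyl]-4′-(triisopropylsilyloxy)-3,2′-bridged flavone TES ether | COc1cc2oc3c(c(=O)c2c(O)c1/C=C/C(C)C)C[C@H](C(C)(C)O[Si](CC)(CC)CC)Oc1cc(O[Si](C(C)C)(C(C)C)C(C)C)ccc1-3 | intermediate
22 | CNP0216454.1, (R)-4′,5-dihydroxy-7-methoxy-6-[(E)-3-methylbut-1-enyl]-3,2′-bridged flavone with free carbinol | COc1cc2oc3c(c(=O)c2c(O)c1/C=C/C(C)C)C[C@H](C(C)(C)O)Oc1cc(O)ccc1-3 | target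

**Step count**

Total step count: 15.
Longest linear sequence: 12 steps (steps 1, 2, 4, 5, 6, 8, 9, 10, 11, 12, 14, 15).

**Steps most likely to fail**

Step 8 (key step). The enolate may be acylated at oxygen, or the amide base may consume the acid chloride, instead of C-aroylation at C4. The lithium-chelated diketonate may also fail to rotate into the geometry needed for fluoride displacement, so that open-chain material accumulates. The fallback sets out from 9 and returns at 14. The lithium enolate of 9 is added to commercial 2,6-difluoro-4-methoxybenzaldehyde (COc1cc(F)c(C=O)c(F)c1) in THF at −78 °C; this aldol addition can only occur at carbon and should give the β-hydroxy ketone F1 as a diastereomer mixture. Dess–Martin oxidation converts it into diketone 13, now isolated, and K2CO3 in DMF at 80 °C closes ring C by the same fluoride displacement to give 14.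

Step 5. The seven-membered closure may be slow, because the acyl-conjugated phenoxide is a weak nucleophile and the epoxide carbon is neopentyl-like; intermolecular opening or base-induced decomposition of the epoxy ketone could then take over. The fallback sets out from 3 and 5 and returns at 9. The caesium phenoxide of 5 (Cs2CO3, DMF, 90–100 °C), not yet acylated and therefore more nucleophilic, opens epoxide 3 intermolecularly at the secondary carbon with inversion to give (4R)-4-[5-(benzyloxy)-2-bromophenoxy]-5-hydroxy-N-methoxy-N,5-dimethylhexanamide F2. TESOTf/2,6-lutidine gives its triethylsilyl ether F3. t-BuLi (2 equiv, THF, −78 °C) generates the aryllithium F4 by bromine–lithium exchange, and this closes onto the Weinreb amide (Parham cyclisation) to give 9. The aryl-dianion acylation of step 4 is bypassed as well.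

Step 9. Fluoride displacement on the electron-rich ring A may be sluggish, or the alkoxide may add at C2 and open the pyranone ring. The fallback sets out from 10 and returns at 15; the benzyloxy group is installed before the ring is built. Acid 10 undergoes mono-substitution of one ortho fluoride by sodium benzyl oxide (BnOH, NaH, DMF, 80 °C; the second fluoride is deactivated by the new alkoxy group) to give 2-(benzyloxy)-6-fluoro-4-methoxybenzoic acid F5. Oxalyl chloride/DMF gives the acid chloride F6. The enolate of 9 (LiN(SiMe3)2, THF, −78 °C) is C-aroylated by F6 to give the benzyloxy fluoroaryl diketone F7, and K2CO3 in DMF at 80–100 °C displaces the single remaining fluoride to give 15 directly. Only one fluoride is present at the closure, so no regiochemical question arises.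

**Further compounds**

F1 | step 8 | (2R)-8-(benzyloxy)-4-[(2,6-difluoro-4-methoxyphenyl)(hydroxy)methyl]-2-[2-(triethylsilyloxy)propan-2-yl]-3,4-dihydro-1-benzoxepin-5(2H)-one (diastereomer mixture at the two new centres) | COc1cc(F)c(C(O)C2C[C@H](C(C)(C)O[Si](CC)(CC)CC)Oc3cc(OCc4ccccc4)ccc3C2=O)c(F)c1
F2 | step 5 | (4R)-4-[5-(benzyloxy)-2-bromophenoxy]-5-hydroxy-N-methoxy-N,5-dimethylhexanamide | CON(C)C(=O)CC[C@H](C(C)(C)O)Oc1cc(OCc2ccccc2)ccc1Br
F3 | step 5 | (4R)-4-[5-(benzyloxy)-2-bromophenoxy]-N-methoxy-N,5-dimethyl-5-(triethylsilyloxy)hexanamide | CON(C)C(=O)CC[C@H](C(C)(C)O[Si](CC)(CC)CC)Oc1cc(OCc2ccccc2)ccc1Br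
F4 | step 5 | aryllithium from F3, (4R)-4-[5-(benzyloxy)-2-lithiophenoxy]-N-methoxy-N,5-dimethyl-5-(triethylsilyloxy)hexanamide | CON(C)C(=O)CC[C@H](C(C)(C)O[Si](CC)(CC)CC)Oc1cc(OCc2ccccc2)ccc1[Li]
F5 | step 9 | 2-(benzyloxy)-6-fluoro-4-methoxybenzoic acid | COc1cc(F)c(C(=O)O)c(OCc2ccccc2)c1
F6 | step 9 | 2-(benzyloxy)-6-fluoro-4-methoxybenzoyl chloride | COc1cc(F)c(C(Cl)=O)c(OCc2ccccc2)c1
F7 | step 9 | (2R)-8-(benzyloxy)-4-[2-(benzyloxy)-6-fluoro-4-methoxybenzoyl]-2-[2-(triethylsilyloxy)propan-2-yl]-3,4-dihydro-1-benzoxepin-5(2H)-one (C4 epimers/enol) | COc1cc(F)c(C(=O)C2C[C@H](C(C)(C)O[Si](CC)(CC)CC)Oc3cc(OCc4ccccc4)ccc3C2=O)c(OCc5ccccc5)c1
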